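**Retrosynthetic overview**

1. Feature: the ring C1 (carbonyl), C2=C3, C4, C5 (carbinol), C6 with its side chain C1′–C2′ (ketone) is the aldol adduct of a C1 methyl ketone, reacting through its methyl carbon C6, with the C5 carbonyl of the oleoyl β-diketone C5–C1′–C2′. An oxygen at C3 relays chirality and leaves last as the C2=C3 alkene.
2. Target ⇒ (E1cB loss of the C3 oxygen) 3-silyloxy-5-hydroxycyclohexanone ⇒ (C5–C6 bond, the only ring closure) 2-(acylmethylidene)-6-methylidene-4-silyloxyoxane, a cyclic enol-ether mask of the triketone that fixes C6 as the nucleophile.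
3. That oxane ⇒ 6-(halomethyl) vinylogous ester ⇒ lactol from acylation (C5–C1′ bond) of the silylated (4R,6S)-6-(chloromethyl)-4-hydroxyoxan-2-one with the methyl ketone enolate made from oleic acid and MeLi.
4. Ring order: the oxane ring is bought; the six-membered carbocycle is the only ring formed, in the key step, as the oxane opens. The lactone C4 stereocentre sets C5 and is then erased.

Key step: step 7

Remark (assumption): the exocyclic vinylogous ester alkene of the oxane intermediates is drawn E; its geometry is lost in step 7, so either isomer or a mixture serves. The lactol of step 3 is a mixture of C2 epimers in equilibrium with its open-chain hydroxy β-diketone.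

**Step 1**
Reactants: 1 oleic acid [(9Z)-octadec-9-enoic acid]; 2 methyllithium
Product: 3 (10Z)-nonadec-10-en-2-one
Conditions: MeLi (2.2 equiv), Et2O, 0 °C → rt; slow inverse quench into ice-cold 1 M HCl
Reagents that add atoms: none
Why: Carboxylic acid to methyl ketone by organolithium addition: the lithium carboxylate takes up one further MeLi to a gem-dialkoxide that collapses to the ketone only on the inverse acidic quench, and the Z-alkene is inert.

**Step 2**
Reactants: 4 (4R,6S)-6-(chloromethyl)-4-hydroxyoxan-2-one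
Product: 5 (4R,6S)-4-(tert-butyldimethylsilyloxy)-6-(chloromethyl)oxan-2-one
Conditions: TBSCl, imidazole, DMF, rt
Reagents that add atoms: tert-butyldimethylsilyl chloride, CC(C)(C)[Si](C)(C)Cl
Why: Standard imidazole-promoted silylation of a secondary alcohol, which leaves the lactone and both stereocentres untouched.

**Step 3**
Reactants: 3 (10Z)-nonadec-10-en-2-one; 5 (4R,6S)-4-(tert-butyldimethylsilyloxy)-6-(chloromethyl)oxan-2-one
Product: 7 (10Z)-1-[(4R,6S)-4-(tert-butyldimethylsilyloxy)-6-(chloromethyl)-2-hydroxyoxan-2-yl]nonadec-10-en-2-one, via lithium (10Z)-nonadeca-1,10-dien-2-olate 6 (not isolated)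
Conditions: LiN(i-Pr)2 (LDA, 2.1 equiv), 3 (2.1 equiv), THF, −78 °C; then 5, −78 °C; AcOH quench at −78 °C
Reagents that add atoms: none
Why: Crossed Claisen-type acylation in which the kinetic methyl-side lithium enolate adds to the lactone carbonyl at −78 °C, the adduct is held as the β-diketonate (hence two equivalents of enolate, the second returning as 3) and closes to the six-membered lactol on protonation, while the primary chloride and the C4 and C6 stereocentres are not touched.

**Step 4**
Reactants: 7 (10Z)-1-[(4R,6S)-4-(tert-butyldimethylsilyloxy)-6-(chloromethyl)-2-hydroxyoxan-2-yl]nonadec-10-en-2-one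
Product: 8 (1E,10Z)-1-[(4R,6S)-4-(tert-butyldimethylsilyloxy)-6-(chloromethyl)oxan-2-ylidene]nonadec-10-en-2-one
Conditions: PPTS (cat.), PhMe, 4 Å MS, 60 °C
Reagents that add atoms: none
Why: Acid-catalysed dehydration of the hemiketal through its oxocarbenium ion gives the conjugated exocyclic β-alkoxy enone (vinylogous ester), the thermodynamic alkene isomer, under conditions mild enough for the silyl ether.

**Step 5**
Reactants: 8 (1E,10Z)-1-[(4R,6S)-4-(tert-butyldimethylsilyloxy)-6-(chloromethyl)oxan-2-ylidene]nonadec-10-en-2-one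
Product: 9 (1E,10Z)-1-[(4R,6S)-4-(tert-butyldimethylsilyloxy)-6-(iodomethyl)oxan-2-ylidene]nonadec-10-en-2-one
Conditions: NaI (10 equiv), NaHCO3 (cat.), 2-butanone, reflux
Reagents that add atoms: sodium iodide, [Na+].[I-]
Why: Finkelstein halide exchange (SN2 at the primary carbon) driven by precipitation of NaCl, run hot because the β-oxygen slows substitution.

**Step 6**
Reactants: 9 (1E,10Z)-1-[(4R,6S)-4-(tert-butyldimethylsilyloxy)-6-(iodomethyl)oxan-2-ylidene]nonadec-10-en-2-one
Product: 10 (1E,10Z)-1-[(4R)-4-(tert-butyldimethylsilyloxy)-6-methylideneoxan-2-ylidene]nonadec-10-en-2-one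
Conditions: DBU (3 equiv), THF, 60 °C; filtration through Et3N-deactivated silica, used at once
Reagents that add atoms: none
Why: E2 dehydrohalogenation of the primary iodide, whose only β-hydrogen sits on C6, gives the exocyclic enol ether as in the standard preparation of hex-5-enopyranosides, deliberately removing the C6 stereocentre and leaving C4 alone.

**Step 7**
Reactants: 10 (1E,10Z)-1-[(4R)-4-(tert-butyldimethylsilyloxy)-6-methylideneoxan-2-ylidene]nonadec-10-en-2-one
Product: 12 (3S,5R)-3-(tert-butyldimethylsilyloxy)-5-hydroxy-5-[(10Z)-2-oxononadec-10-en-1-yl]cyclohexan-1-one, via open-chain α-mercurio triketone 11 (not isolated)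
Conditions: Hg(OCOCF3)2 (10 mol %), acetone–H2O (5:1), 0 °C → rt
Reagents that add atoms: water, O
Why: Proposed new method: Hg(OCOCF3)2 adds to the electron-rich exocyclic enol ether, water traps the oxocarbenium ion at the former oxane C6, and the hemiketal collapses with the ring oxygen leaving as the enol of the β-diketone, which gives the α-mercurio methyl ketone 11 in which the nucleophilic carbon is fixed as C6. That carbon then adds to the nearer diketone carbonyl (C5) in a 6-(enolendo)-exo-trig aldol that forms the C5–C6 bond and closes the carbocycle, and protonolysis of the mercury aldolate returns the catalyst. The closest known reaction is the Ferrier carbocyclisation of hex-5-enopyranosides to β-hydroxycyclohexanones, where the acceptor is an aldehyde; a ketone acceptor set free as a β-diketone is the untested extension. The new C5 stereocentre is controlled by the C3 silyloxy group through a chair transition state with that group equatorial and the metal-bridged acceptor oxygen axial, so the hydroxyl should come out trans to the silyloxy group, which is 5R. The step needs chemoselective mercuration, secured by the far higher nucleophilicity of the simple enol ether over the push–pull vinylogous ester alkene and the remote Z-alkene together with the low catalyst loading, and regioselective aldol, secured because only C6 carries the metal, only attack at C5 gives a six-membered ring, and the near-neutral medium offers no base for the competing C1′-to-C1 closure, retro-aldol or aromatisation. Since C3 is removed later, any cis diastereomer would end as the enantiomer of the target and is to be separated at this stage.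

**Step 8**
Reactants: 12 (3S,5R)-3-(tert-butyldimethylsilyloxy)-5-hydroxy-5-[(10Z)-2-oxononadec-10-en-1-yl]cyclohexan-1-one
Product: 13 (3S,5R)-3,5-dihydroxy-5-[(10Z)-2-oxononadec-10-en-1-yl]cyclohexan-1-one
Conditions: HF·pyridine, pyridine, THF, 0 °C → rt
Reagents that add atoms: none
Why: Fluoride-mediated desilylation under buffered, mildly acidic conditions frees the secondary alcohol without retro-aldol or dehydration of the β-hydroxy ketone units and without touching either stereocentre.

**Step 9**
Reactants: 13 (3S,5R)-3,5-dihydroxy-5-[(10Z)-2-oxononadec-10-en-1-yl]cyclohexan-1-one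
Product: 15 (5R)-5-hydroxy-5-[(10Z)-2-oxononadec-10-en-1-yl]cyclohex-2-en-1-one, via secondary mesylate 14 (not isolated)
Conditions: MsCl (1.2 equiv), Et3N (4 equiv), CH2Cl2, −20 °C → 0 °C; neutral work-up
Reagents that add atoms: none
Why: Selective sulfonylation of the secondary over the tertiary alcohol followed by E1cB elimination of the β-mesyloxy ketone through the C2 enolate gives the conjugated C2=C3 enone, the tertiary C5 hydroxyl being a far poorer leaving group so that its configuration is retained.

**Compound list**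

1 | oleic acid, (9Z)-octadec-9-enoic acid | CCCCCCCC/C=C\CCCCCCCC(=O)O | starting material
2 | methyllithium | [Li]C | starting material
3 | (10Z)-nonadec-10-en-2-one | CCCCCCCC/C=C\CCCCCCCC(C)=O | intermediate
4 | (4R,6S)-6-(chloromethyl)-4-hydroxyoxan-2-one | O=C1C[C@H](O)C[C@@H](CCl)O1 | starting material
5 | (4R,6S)-4-(tert-butyldimethylsilyloxy)-6-(chloromethyl)oxan-2-one | O=C1C[C@H](O[Si](C)(C)C(C)(C)C)C[C@@H](CCl)O1 | intermediate
6 | lithium (10Z)-nonadeca-1,10-dien-2-olate | CCCCCCCC/C=C\CCCCCCCC(=C)O[Li] | intermediate (not isolated)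
7 | (10Z)-1-[(4R,6S)-4-(tert-butyldimethylsilyloxy)-6-(chloromethyl)-2-hydroxyoxan-2-yl]nonadec-10-en-2-one (C2 epimers) | CCCCCCCC/C=C\CCCCCCCC(=O)CC1(O)C[C@H](O[Si](C)(C)C(C)(C)C)C[C@@H](CCl)O1 | intermediate
8 | (1E,10Z)-1-[(4R,6S)-4-(tert-butyldimethylsilyloxy)-6-(chloromethyl)oxan-2-ylidene]nonadec-10-en-2-one | CCCCCCCC/C=C\CCCCCCCC(=O)/C=C1\C[C@H](O[Si](C)(C)C(C)(C)C)C[C@@H](CCl)O1 | intermediate
9 | (1E,10Z)-1-[(4R,6S)-4-(tert-butyldimethylsilyloxy)-6-(iodomethyl)oxan-2-ylidene]nonadec-10-en-2-one | CCCCCCCC/C=C\CCCCCCCC(=O)/C=C1\C[C@H](O[Si](C)(C)C(C)(C)C)C[C@@H](CI)O1 | intermediate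
10 | (1E,10Z)-1-[(4R)-4-(tert-butyldimethylsilyloxy)-6-methylideneoxan-2-ylidene]nonadec-10-en-2-one | CCCCCCCC/C=C\CCCCCCCC(=O)/C=C1\C[C@H](O[Si](C)(C)C(C)(C)C)CC(=C)O1 | intermediate (key-step precursor)
11 | [(4S,16Z)-4-(tert-butyldimethylsilyloxy)-2,6,8-trioxopentacos-16-en-1-yl]mercury trifluoroacetate | CCCCCCCC/C=C\CCCCCCCC(=O)CC(=O)C[C@H](O[Si](C)(C)C(C)(C)C)CC(=O)C[Hg]OC(=O)C(F)(F)F | intermediate (not isolated)
12 | (3S,5R)-3-(tert-butyldimethylsilyloxy)-5-hydroxy-5-[(10Z)-2-oxononadec-10-en-1-yl]cyclohexan-1-one | CCCCCCCC/C=C\CCCCCCCC(=O)C[C@]1(O)C[C@H](O[Si](C)(C)C(C)(C)C)CC(=O)C1 | intermediate (key-step product)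
13 | (3S,5R)-3,5-dihydroxy-5-[(10Z)-2-oxononadec-10-en-1-yl]cyclohexan-1-one | CCCCCCCC/C=C\CCCCCCCC(=O)C[C@]1(O)C[C@H](O)CC(=O)C1 | intermediate
14 | (1S,3R)-3-hydroxy-5-oxo-3-[(10Z)-2-oxononadec-10-en-1-yl]cyclohexyl methanesulfonate | CCCCCCCC/C=C\CCCCCCCC(=O)C[C@]1(O)C[C@H](OS(C)(=O)=O)CC(=O)C1 | intermediate (not isolated)
15 | (5R)-5-hydroxy-5-[(10Z)-2-oxononadec-10-en-1-yl]cyclohex-2-en-1-one (CNP0165051.1) | CCCCCCCC/C=C\CCCCCCCC(=O)C[C@]1(O)CC=CC(=O)C1 | target

**Step count**

Total steps: 9. Longest linear sequence: 8 (steps 2–9 from 4; the oleic acid branch, steps 1 and 3–9, is equally long).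

**Steps most likely to fail, with fallbacks**

Step 7 (proposed new method). What may go wrong:
- protonolysis of the carbon–mercury bond of 11 by the acidic β-diketone before ring closure, after which the free triketone cyclises through C1′ or loses silanol;
- capture of the catalyst at the diketone carbon;
- erosion of facial selectivity at C5, which would appear as the enantiomer after step 9.

Fallback by known chemistry, setting out from 3 and returning at 13: the C5–C1′ bond is made by intermolecular aldol addition to a ring that already exists, so no β-diketone is ever present. Enolate 6 (from 3, LiN(i-Pr)2, THF, −78 °C), transmetalated with anhydrous CeCl3 to suppress enolisation, is added to the C2-symmetric, quinic-acid-derived (3R,5R)-3,5-bis(tert-butyldimethylsilyloxy)cyclohexan-1-one F1, expected to be purchasable. Its two carbonyl faces are equivalent, so a single adduct, (10Z)-1-[(3R,5R)-1-hydroxy-3,5-bis(tert-butyldimethylsilyloxy)cyclohexyl]nonadec-10-en-2-one F2, is expected. HF·pyridine should give (10Z)-1-[(3R,5R)-1,3,5-trihydroxycyclohexyl]nonadec-10-en-2-one F3. The two secondary hydroxyls of F3 differ only in their relation to the side chain, and this is used to tell them apart. MeOH, HC(OMe)3 and PPTS should close the side-chain ketone onto the hydroxyl cis to the side chain, giving the bridged methyl ketal 3-[(8Z)-heptadec-8-en-1-yl]-3-methoxy-2-oxabicyclo[3.3.1]nonane-5,7-diol F4 (ring configuration as in F3, ketal carbon unassigned). In F4 only the secondary hydroxyl cis to the tertiary one is free. Dess–Martin periodinane (NaHCO3, CH2Cl2) should oxidise it to 3-[(8Z)-heptadec-8-en-1-yl]-5-hydroxy-3-methoxy-2-oxabicyclo[3.3.1]nonan-7-one F5. AcOH–THF–H2O then opens the ketal to 13, with both stereocentres as in the main route, and step 9 follows.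

Step 3. What may go wrong: proton transfer from the lactone to the enolate followed by β-elimination of the silyloxy group, or reversal of the addition so that conversion stalls.

Fallback setting out from 3 and 5 and returning at 8: the carbon nucleophile is changed to an acetylide, whose addition to δ-lactones is fast and irreversible at −78 °C. Ketone 3 is converted in one flask into the alkyne: LiN(i-Pr)2 then ClP(O)(OEt)2 gives diethyl (10Z)-nonadeca-1,10-dien-2-yl phosphate F6 (not isolated), and a further 2.2 equivalents of LiN(i-Pr)2 eliminate it to (10Z)-nonadec-10-en-1-yne F7. Its lithium acetylide (n-BuLi, THF, −78 °C) should add once to 5 to give the alkynyl lactol (4R,6S)-4-(tert-butyldimethylsilyloxy)-6-(chloromethyl)-2-[(10Z)-nonadec-10-en-1-yn-1-yl]oxan-2-ol F8. Meyer–Schuster rearrangement (Ph3PAuNTf2 cat., wet CH2Cl2, rt) transposes the oxygen and should deliver vinylogous ester 8 directly, replacing steps 3 and 4.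

Step 6. What may go wrong: N-alkylation of DBU by the primary iodide, vinylogous E1cB loss of the silyloxy group through γ-deprotonation, or migration of the exocyclic double bond into the ring during isolation.

Fallback setting out from 9 and returning at 10: base-free syn-elimination. PhSeNa (pre-formed from PhSeSePh and NaBH4 in EtOH, no excess hydride; then DMF, rt) should displace iodide to give (1E,10Z)-1-[(4R,6S)-4-(tert-butyldimethylsilyloxy)-6-[(phenylselanyl)methyl]oxan-2-ylidene]nonadec-10-en-2-one F9. NaIO4 with NaHCO3 in MeOH–THF–H2O oxidises selenium only, giving the selenoxide (1E,10Z)-1-[(4R,6S)-4-(tert-butyldimethylsilyloxy)-6-[(phenylseleninyl)methyl]oxan-2-ylidene]nonadec-10-en-2-one F10. Warmed in toluene with i-Pr2NH, F10 should eliminate toward its only β-hydrogen (C6–H) to give 10.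

**Further compounds**

F1 | step 7 | (3R,5R)-3,5-bis(tert-butyldimethylsilyloxy)cyclohexan-1-one | O=C1C[C@H](O[Si](C)(C)C(C)(C)C)C[C@@H](O[Si](C)(C)C(C)(C)C)C1
F2 | step 7 | (10Z)-1-[(3R,5R)-1-hydroxy-3,5-bis(tert-butyldimethylsilyloxy)cyclohexyl]nonadec-10-en-2-one | CCCCCCCC/C=C\CCCCCCCC(=O)CC1(O)C[C@H](O[Si](C)(C)C(C)(C)C)C[C@@H](O[Si](C)(C)C(C)(C)C)C1
F3 | step 7 | (10Z)-1-[(3R,5R)-1,3,5-trihydroxycyclohexyl]nonadec-10-en-2-one | CCCCCCCC/C=C\CCCCCCCC(=O)CC1(O)C[C@H](O)C[C@@H](O)C1
F4 | step 7 | 3-[(8Z)-heptadec-8-en-1-yl]-3-methoxy-2-oxabicyclo[3.3.1]nonane-5,7-diol (ring configuration as in F3, ketal carbon unassigned) | CCCCCCCC/C=C\CCCCCCCC1(OC)C[C@]2(O)C[C@H](O1)C[C@@H](O)C2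
F5 | step 7 | 3-[(8Z)-heptadec-8-en-1-yl]-5-hydroxy-3-methoxy-2-oxabicyclo[3.3.1]nonan-7-one (ring configuration as in F4) | CCCCCCCC/C=C\CCCCCCCC1(OC)C[C@]2(O)C[C@H](O1)CC(=O)C2
F6 | step 3 | diethyl (10Z)-nonadeca-1,10-dien-2-yl phosphate | CCCCCCCC/C=C\CCCCCCCC(=C)OP(=O)(OCC)OCC
F7 | step 3 | (10Z)-nonadec-10-en-1-yne | CCCCCCCC/C=C\CCCCCCCC#C
F8 | step 3 | (4R,6S)-4-(tert-butyldimethylsilyloxy)-6-(chloromethyl)-2-[(10Z)-nonadec-10-en-1-yn-1-yl]oxan-2-ol (C2 epimers) | CCCCCCCC/C=C\CCCCCCCC#CC1(O)C[C@H](O[Si](C)(C)C(C)(C)C)C[C@@H](CCl)O1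
F9 | step 6 | (1E,10Z)-1-[(4R,6S)-4-(tert-butyldimethylsilyloxy)-6-[(phenylselanyl)methyl]oxan-2-ylidene]nonadec-10-en-2-one | CCCCCCCC/C=C\CCCCCCCC(=O)/C=C1\C[C@H](O[Si](C)(C)C(C)(C)C)C[C@@H](C[Se]c2ccccc2)O1
F10 | step 6 | (1E,10Z)-1-[(4R,6S)-4-(tert-butyldimethylsilyloxy)-6-[(phenylseleninyl)methyl]oxan-2-ylidene]nonadec-10-en-2-one | CCCCCCCC/C=C\CCCCCCCC(=O)/C=C1\C[C@H](O[Si](C)(C)C(C)(C)C)C[C@@H](C[Se](=O)c2ccccc2)O1
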